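solid substrate 0.29 M; solid reagent 0.800 equiv; time 20 h

    partner ⇌ dormant form (K1 = 0.82, k1 = 0.019 /min)
    dissolved substrate + target → side product (k2 = 0.013 /M/min)
    dissolved substrate + partner → target (k3 = 0.087 /M/min)
    solid substrate ⇌ dissolved substrate, rate k4*(cs4 - [dissolved substrate]) while solid is left; crystals form when [dissolved substrate] > cs4 (cs4 = 0.15 M, k4 = 0.026 /min)
    solid reagent ⇌ partner, rate k5*(cs5 - [partner]) while solid is left; crystals form when [partner] > cs5 (cs5 = 0.22 M, k5 = 0.022 /min)
    solid product ⇌ target, rate k6*(cs6 - [target]) while solid is left; crystals form when [target] > cs6 (cs6 = 47 mM, k6 = 0.40 /min)

- percent here means solid substrate units held: one side product counts as two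
- what is said of target includes solid product
- solid substrate, solid product, solid reagent is a solid; its amount is given per volume of the solution
- at the start none of the solid substrate is in solution
- at the start none of the solid reagent is in solution
- dissolved substrate means what is dissolved; the solid is not counted in it
- run time (flask): 20 h

- amount of target and solid product together at 20 h, in percent of the solid substrate charged
- concentration of dissolved substrate in solution at 20 h, in percent of saturation

I started from the small charge, the 0.800 equiv of solid reagent: it stood below the one equivalent of substrate, so it was the limiting reagent and 80.0% of target was the ceiling. Each target took one partner and one substrate unit, and each side product, counted as two units, also took one partner. I wrote y for target with solid product, q for side product, a for substrate left and r for reagent left in any form, each in percent of the substrate charged. The two balances were y + q + a = 100% and y + 0.5q + r = 80.0%.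

Removing q gave y = S + a − 2r, with S = 60.0%, twice the ceiling less the whole substrate charge, the spent-out yield: the y that stands when a and r are both zero. No rate constant enters it. S was my lower bound for as long as a stayed above 2r.

For the upper end, an estimate and not a strict bound, I set r to zero, which left an excess of 20.0%. The ceiling lay far above the solubility of target, so I held dissolved target at 47 mM. Step 2 then became pseudo-first-order in dissolved substrate, with constant 0.0367 /h. Over 20 h the excess fell to 9.61%, which gave y = 69.6% and 18.6% of saturation. My bracket for y was 60.0% to 69.6%.

The forecast gave y = 62% (56% to 68%) and 17% of saturation (11% to 24%), on the grounds of “a slow leak that takes a modest share of the product”; its central y stood inside my bracket, while its range reached below S at the low end.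

The flask gave y = 62.0% and 15.9% of saturation, inside my bracket. At 20.0 h this flask held 8.21% as dissolved substrate, with 0.00484 M of partner and 0.00418 M of dormant form, and S + a − 2r came to 62.0%. The neighbour with 0.480 equiv of solid reagent has S = −4.00%. Its 25.8% of dissolved substrate, 2.70 × 10⁻⁴ M of partner and 2.59 × 10⁻⁴ M of dormant form give 21.4%, and that neighbour held 21.4% at 20.0 h.

The numbers come from no measurement; the result is computed.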